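## The problem

Atom labels used throughout: O1; C2 bears Ar1 (3,4-dimethoxyphenyl); C3 and C4 bear the methyl groups; C5 bears Ar2 (4-hydroxy-3,5-dimethoxyphenyl).

1. Target 14 is a 2,5-diaryl-3,4-dimethyloxolane with one ring (O1, C2, C3, C4, C5) and four contiguous stereocentres, C2 (S), C3 (S), C4 (R) and C5 (R). The relative configuration is 2,3-trans, 3,4-cis, 4,5-trans, so both aryl rings lie on the face opposite to both methyl groups.
2. The ring is easy to close. The hard part is that the compound is pseudo-meso: with two equal aryl rings it would be achiral, so its absolute configuration is only the decision which end of a mirror-symmetric chain receives Ar1 and which receives Ar2.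
3. Ar1 and Ar2 differ only in remote oxygen substituents, so no reagent can be expected to tell the two ends apart once both rings are in place. The ends must be differentiated earlier.
4. The feature that makes the key step possible: without the aryl rings, the unit O1–C2–C3–C4–C5 with its cis methyl groups on C3 and C4 has a mirror plane through O1 and the midpoint of the C3–C4 bond. At the diacid oxidation level this unit is the five-membered ring of the meso anhydride 2.
5. C3 and C4 cannot be corrected once set, and their cis relation is the less stable one; it is lost whenever a neighbouring carbonyl or oxocarbenium carbon enolises. In return, each controls its benzylic neighbour by 1,2-induction (C4 to C5, C3 to C2), and the trans relations wanted there are also the more stable ones.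
6. The C2–O1 and C5–O1 bonds are benzylic ethers of electron-rich arenes. Acid ionises them (epimerisation, or capture by the other aryl ring to an aryltetralin), hydrogenolysis can cut them, and the free phenol adds a quinone methide channel at C5 and sensitivity to oxidants.

## Retrosynthesis

**Disconnection 1 (O–benzyl bond, 14 to 13).** Only the phenolic oxygen changes. It must be masked because the route uses an aryllithium, hydrides and a Lewis acid, and because a free para-hydroxyl group would make C5–O1 much more labile in the Lewis acid step. The forward reaction has only to spare the two ring C–O bonds.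

**Disconnection 2 (C2–Ar1 bond, 13 to oxocarbenium ion 12 plus veratrole 11; 12 from lactol 10, 10 from lactone 9).**
- Three bonds at C2 could be cut.
- Cutting C2–H (hydride onto a 2-aryl oxocarbenium ion) is the usual choice. Hydride would enter anti to the C3 methyl group and leave Ar1 cis to it. An aryl-conjugated cation also loses its C3 proton easily, which would erase the cis-dimethyl relation.
- Cutting O1–C2 gives a 1,4-diol with two similar benzylic alcohols that cannot be addressed separately.
- Cutting C2–Ar1 turns the same facial bias into an advantage: the arene enters anti to both methyl groups and gives 2,3-trans and 2,5-cis directly.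
- 11 is symmetric and reacts para to a methoxy group, so it supplies exactly the 3,4-dimethoxyphenyl pattern. The precursor has one aryl ring and one stereocentre less.
- This fixes the order of events. Ar1 enters last by electrophilic aromatic substitution. Ar2, whose pattern that reaction would not deliver reliably, enters first as an organometal.

**Disconnection 3 (O1–C2 acyl bond and C5–H bond, 9 to hydroxy acid 8 to keto acid 7).** Opening the lactone and oxidising C5 removes the ring and a further stereocentre. The acyclic aryl ketone is the right stage to set C5. Open-chain 1,2-induction from C4 gives the OH/CH3-anti alcohol, which is the 4,5-trans lactone, whereas hydride delivery to a cyclic cation at C5 would give 4,5-cis. The forward reaction must be a fast, non-basic reduction by a bulky hydride, so that C4 does not enolise.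

**Disconnection 4 (C5–Ar2 bond, 7 to anhydride 2 plus arylzinc reagent 6; the key step).**
- With Ar2 removed, C2 and C5 become equivalent carbonyl groups and the carbon skeleton collapses to the achiral six-carbon ring of 2.
- Every other C–C cut in 7 (C3–C4, C4–C5, C–CH3) leaves a chiral fragment whose centres would have to be built one at a time.
- The forward reaction is a catalytic, enantiotopic-group-selective acyl cross-coupling. It should attach the first aryl ring, differentiate the termini (ketone at C5, acid at C2) and fix the absolute sense of C3 and C4 in one operation.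

**Disconnection 5 (2 to diacid 1; 6 to aryllithium 5 to bromide 4 to bromophenol 3).** The C3–C4 bond and the erythro relation of the methyl groups are bought with commercial 1; dehydration gives 2. The zinc reagent is reached from commercial 3 by O-benzylation, halogen–lithium exchange and transmetallation.

## Roads not taken

**Alternative 1 (the route most chemists would draw first).**
- Cut: C4–C5 by an aldol reaction, the chain then grown towards C2, and the C3 methyl group added last.
- Forward: an auxiliary-controlled, anti-selective propionate aldol reaction should give, after removal of the auxiliary, hydroxy ester A1. Protection, reduction, one-carbon homologation and oxidation lead to lactone A2, whose enolate is methylated. The end game would be as in steps 5 to 7.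
- Why the chosen plan is better: the enolate of A2 is attacked anti to the C4 methyl group, so the product is the 3,4-trans lactone A3, the C3 epimer of 9. The cis relation would need a further deprotonation and kinetic protonation. The aldol must be of the less general anti type, a stoichiometric auxiliary is consumed, and 9 is reached in about twice as many steps. The four centres are treated one by one and the hidden symmetry is unused.

**Alternative 2.**
- Cut: the central C3–C4 bond.
- Forward: oxidative hetero-coupling of the enolates of two aryl ethyl ketones to the 1,4-diketone A4, then double reduction and cyclodehydration. On paper this is the most convergent plan.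
- Why the chosen plan is better: three selectivities are asked of one bond formation. The first is hetero- against homo-coupling of nearly identical partners. The second is erythro against threo, with both alpha-centres of A4 still enolisable and free to drift to the more stable threo series. The third is absolute configuration, although the enantiomers of A4 differ only in which aryl ketone sits next to which methine. That third demand is exactly the Ar1/Ar2 discrimination that cannot be expected of a reagent. The chosen plan never makes the C3–C4 bond.

**Alternative 3.**
- Cut: O1–C5 and C2–C3, a (3+2) cycloaddition with strain release.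
- Forward: Lewis acid catalysed reaction of donor–acceptor cyclopropane A5 with an aryl aldehyde to the oxolane-3,3-diester A6. The ring and the 2,5-cis relation are made in one stereospecific step.
- Why the chosen plan is better: the reaction inverts the donor carbon, so the 4,5-trans product requires the cis-aryl/methyl cyclopropane A5 as a single enantiomer, a harder target than 2. C3 arrives as a quaternary malonate carbon. Converting C(CO2Me)2 to CH(CH3) costs four to five steps (dealkoxycarbonylation, reduction, activation, reduction). The C3 configuration would then rest on a protonation between an aryl group on one face and a methyl group on the other, with no clear bias.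

Key step: step 3

The enantiomer of the phosphinooxazoline ligand is chosen to direct rhodium to the carbonyl group next to the (R)-configured carbon of 2. The two ligand enantiomers are equally available.

## Route

Step 1
Reactants: 1 meso-2,3-dimethylsuccinic acid
Product: 2 cis-3,4-dimethyloxolane-2,5-dione (meso-2,3-dimethylsuccinic anhydride)
Conditions: AcCl (neat), reflux; evaporation
Reagents that add atoms: none
Why: Dehydrative cyclisation of a 1,4-diacid through the mixed anhydride (5-exo-trig); no base is present, so both alpha-centres should keep the erythro relation and the cis (meso) anhydride should result.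

Step 2
Reactants: 3 4-bromo-2,6-dimethoxyphenol
Product: 4 2-(benzyloxy)-5-bromo-1,3-dimethoxybenzene
Conditions: BnBr, K2CO3, DMF, rt
Reagents that add atoms: benzyl bromide, BrCc1ccccc1
Why: Williamson ether synthesis on the phenoxide; the benzyl ether masks the acidic OH against the organolithium, hydride and Lewis acid steps and is removable at the end under neutral conditions.

Step 3
Reactants: 4 2-(benzyloxy)-5-bromo-1,3-dimethoxybenzene; 2 cis-3,4-dimethyloxolane-2,5-dione
Product: 7 (2S,3R)-4-[4-(benzyloxy)-3,5-dimethoxyphenyl]-2,3-dimethyl-4-oxobutanoic acid, via aryllithium 5 (not isolated), via arylzinc triflate 6 (not isolated)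
Conditions: 4, n-BuLi, THF, −78 °C; Zn(OTf)2, −78 °C to rt; then 2, [Rh(cod)Cl]2 (cat.), t-Bu-PHOX (cat., enantiomer chosen for the 2S,3R keto acid), THF, 50 °C; aq. HCl
Reagents that add atoms: none
Why: This is an enantioselective acyl cross-coupling of a cyclic meso anhydride with an arylzinc reagent (Negishi-type acylation used as a desymmetrisation), a known reaction type for meso succinic anhydrides. Rh(I) bound to the chiral P,N-ligand inserts into one of the two enantiotopic acyl C–O bonds of 2 to give an acyl-rhodium carboxylate; transmetallation from 6 and reductive elimination form the C5–aryl bond and release the zinc carboxylate of 7, which the acid work-up protonates. No ring is closed; the anhydride ring is opened once. No bond to C3 or C4 is touched: both centres come from 2 with their cis (erythro) relation, and the ligand alone decides which of them ends up next to the ketone, that is, the absolute configuration (2S,3R). Three selectivities are needed: between the enantiotopic carbonyl groups (the mirror symmetry of 2 leaves the catalyst as the only source of bias, and the methyl groups next to the reacting carbonyls give the ligand something to read), single arylation (aryl ketone and carboxylate are inert to arylzinc reagents), and retention at the carbon alpha to the new ketone (non-basic medium). In one operation the C2–C5 chain should receive its first aryl ring, two different termini and its handedness.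

Step 4
Reactants: 7 (2S,3R)-4-[4-(benzyloxy)-3,5-dimethoxyphenyl]-2,3-dimethyl-4-oxobutanoic acid
Product: 9 (3S,4R,5R)-5-[4-(benzyloxy)-3,5-dimethoxyphenyl]-3,4-dimethyloxolan-2-one (3,4-cis, 4,5-trans), via hydroxy acid 8 (not isolated)
Conditions: L-Selectride (2.2 equiv), THF, −78 °C; then 2 M HCl, rt
Reagents that add atoms: none
Why: Felkin–Anh-controlled ketone reduction: the first equivalent deprotonates the acid, and the second attacks the aryl ketone anti to the CH(CH3)CO2Li group and past the hydrogen of C4, which should set C5 as R (OH anti to the C4 methyl group). Acidification closes the gamma-lactone (5-exo-trig) with retention at C5, so the aryl ring stands trans to the C4 methyl group. Low temperature and fast hydride transfer should leave the enolisable C4 untouched.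

Step 5
Reactants: 9 (3S,4R,5R)-5-[4-(benzyloxy)-3,5-dimethoxyphenyl]-3,4-dimethyloxolan-2-one
Product: 10 (3S,4R,5R)-5-[4-(benzyloxy)-3,5-dimethoxyphenyl]-3,4-dimethyloxolan-2-ol (mixture of anomers)
Conditions: DIBAL-H (1.1 equiv), CH2Cl2, −78 °C; aq. Rochelle salt
Reagents that add atoms: none
Why: Partial reduction of a gamma-lactone; the aluminium hemiacetal is stable at −78 °C and gives the lactol on work-up. The anomeric centre is of no consequence because both anomers converge in step 6, and the aryl ethers are inert.

Step 6
Reactants: 10 (3S,4R,5R)-5-[4-(benzyloxy)-3,5-dimethoxyphenyl]-3,4-dimethyloxolan-2-ol; 11 veratrole (1,2-dimethoxybenzene)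
Product: 13 (2S,3S,4R,5R)-5-[4-(benzyloxy)-3,5-dimethoxyphenyl]-2-(3,4-dimethoxyphenyl)-3,4-dimethyloxolane, via oxocarbenium ion 12 (not isolated)
Conditions: 11 (5 equiv), BF3·OEt2 (1.5 equiv), CH2Cl2, −78 to −30 °C; aq. NaHCO3
Reagents that add atoms: none
Why: Friedel–Crafts arylation of a lactol-derived five-membered oxocarbenium ion; 11 reacts para to a methoxy group and so delivers the 3,4-dimethoxyphenyl pattern. The arene should approach C2 of 12 from the face opposite to the C3 and C4 methyl groups, which sets C2 as S (2,3-trans, 2,5-cis). This epimer is also the more stable one, so any reversibility works in the same direction.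

Step 7
Reactants: 13 (2S,3S,4R,5R)-5-[4-(benzyloxy)-3,5-dimethoxyphenyl]-2-(3,4-dimethoxyphenyl)-3,4-dimethyloxolane
Product: 14 4-[(2R,3R,4S,5S)-5-(3,4-dimethoxyphenyl)-3,4-dimethyloxolan-2-yl]-2,6-dimethoxyphenol (target)
Conditions: H2 (1 atm), 10% Pd/C, EtOAc, rt, stopped after one equivalent
Reagents that add atoms: none
Why: Hydrogenolysis of an aryl benzyl ether; the unhindered primary benzylic C–O bond should be cleaved much faster than the two secondary ring C–O bonds flanked by methyl groups, provided the solvent is acid-free. No stereocentre is touched.

## Compound list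

1 | meso-2,3-dimethylsuccinic acid, (2R,3S) | OC(=O)[C@H](C)[C@H](C)C(O)=O | starting material
2 | cis-3,4-dimethyloxolane-2,5-dione, (3R,4S), meso | O=C1OC(=O)[C@H](C)[C@@H]1C | intermediate
3 | 4-bromo-2,6-dimethoxyphenol | COc1cc(Br)cc(OC)c1O | starting material
4 | 2-(benzyloxy)-5-bromo-1,3-dimethoxybenzene | COc1cc(Br)cc(OC)c1OCc1ccccc1 | intermediate
5 | [4-(benzyloxy)-3,5-dimethoxyphenyl]lithium | [Li]c1cc(OC)c(OCc2ccccc2)c(OC)c1 | intermediate
6 | [4-(benzyloxy)-3,5-dimethoxyphenyl]zinc triflate | O=S(=O)(O[Zn]c1cc(OC)c(OCc2ccccc2)c(OC)c1)C(F)(F)F | intermediate
7 | (2S,3R)-4-[4-(benzyloxy)-3,5-dimethoxyphenyl]-2,3-dimethyl-4-oxobutanoic acid | O=C(c1cc(OC)c(OCc2ccccc2)c(OC)c1)[C@H](C)[C@H](C)C(O)=O | intermediate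
8 | (2S,3R,4R)-4-[4-(benzyloxy)-3,5-dimethoxyphenyl]-4-hydroxy-2,3-dimethylbutanoic acid | O[C@@H](c1cc(OC)c(OCc2ccccc2)c(OC)c1)[C@H](C)[C@H](C)C(O)=O | intermediate
9 | (3S,4R,5R)-5-[4-(benzyloxy)-3,5-dimethoxyphenyl]-3,4-dimethyloxolan-2-one | O=C1O[C@@H](c2cc(OC)c(OCc3ccccc3)c(OC)c2)[C@H](C)[C@@H]1C | intermediate
10 | (3S,4R,5R)-5-[4-(benzyloxy)-3,5-dimethoxyphenyl]-3,4-dimethyloxolan-2-ol, anomer mixture | OC1O[C@@H](c2cc(OC)c(OCc3ccccc3)c(OC)c2)[C@H](C)[C@@H]1C | intermediate
11 | veratrole (1,2-dimethoxybenzene) | COc1ccccc1OC | starting material
12 | (3S,4R,5R)-5-[4-(benzyloxy)-3,5-dimethoxyphenyl]-3,4-dimethyl-4,5-dihydro-3H-furan-1-ium (oxocarbenium ion, C2=O1+) | C1=[O+][C@@H](c2cc(OC)c(OCc3ccccc3)c(OC)c2)[C@H](C)[C@@H]1C | intermediate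
13 | (2S,3S,4R,5R)-5-[4-(benzyloxy)-3,5-dimethoxyphenyl]-2-(3,4-dimethoxyphenyl)-3,4-dimethyloxolane | COc1ccc([C@H]2O[C@@H](c3cc(OC)c(OCc4ccccc4)c(OC)c3)[C@H](C)[C@@H]2C)cc1OC | intermediate
14 | 4-[(2R,3R,4S,5S)-5-(3,4-dimethoxyphenyl)-3,4-dimethyloxolan-2-yl]-2,6-dimethoxyphenol | COc1ccc([C@H]2O[C@@H](c3cc(OC)c(O)c(OC)c3)[C@H](C)[C@@H]2C)cc1OC | target

## Step count and least certain steps

Total step count: 7. Longest linear sequence: 6 steps (1, 2, 7, 9, 10, 13, 14). The branch 3, 4, 7 is of equal length.

**Step 3 (key step).**
- What may go wrong: incomplete discrimination between the enantiotopic carbonyl groups. Transmetallation from the poorly soluble zinc triflate may also be slow, which lets an uncatalysed, unselective background acylation compete. Slow enolisation alpha to the new ketone at 50 °C would erode the erythro relation.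
- Partial remedy: moderate enantiomeric purity could be raised by crystallising 7 as a salt with a chiral amine, or by crystallising 9.
- Fallback (sets out from 2, returns at 9): alcoholysis instead of arylation becomes the symmetry-breaking event. Methanolysis of 2 is catalysed by a modified cinchona alkaloid, choosing the pseudo-enantiomer that opens the carbonyl group next to the (S)-carbon. It should give (2R,3S)-4-methoxy-2,3-dimethyl-4-oxobutanoic acid F1. Coupling with ethanethiol (DCC, DMAP) gives methyl (2S,3R)-4-(ethylsulfanyl)-2,3-dimethyl-4-oxobutanoate F2. A palladium-catalysed Fukuyama ketone synthesis with 6 gives methyl (2S,3R)-4-[4-(benzyloxy)-3,5-dimethoxyphenyl]-2,3-dimethyl-4-oxobutanoate F3. Reduction of F3 under the conditions of step 4 should close directly to 9 with loss of methanol.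

**Step 4.**
- What may go wrong: poor facial selectivity, because the two alkyl substituents on C4 differ less in size than the model assumes. Competing enolisation of the hindered ketone by the basic borohydride would scramble C4.
- Fallback (sets out from 7, returns at 9): correction by inversion instead of induction. The ketone is reduced without control (NaBH4, then acid) and the lactones are separated. The (3S,4R,5S)-configured 4,5-cis lactone F4 is saponified (LiOH, careful neutralisation) to (2S,3R,4S)-4-[4-(benzyloxy)-3,5-dimethoxyphenyl]-4-hydroxy-2,3-dimethylbutanoic acid F5. F5 is reclosed under Mitsunobu conditions (PPh3, DIAD), the carboxylate displacing the activated benzylic oxygen with inversion at C5 to give 9. A partly ionic course would lead to the same, more stable trans lactone.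

**Step 6.**
- What may go wrong: loss of the C3 proton from 12 to an enol ether and reprotonation, which would turn the cis-dimethyl unit into the more stable trans one. The product may ionise at C2 or C5, followed by attack of the other aryl ring (aryltetralin formation) or of excess 11. The Lewis acid may also remove the benzyl group.
- Fallback (sets out from 10, returns at 13): an aryl-metal replaces the arene and an anomeric sulfone replaces the lactol, so no strong Lewis acid is needed and the cation is trapped much faster. Treatment of 10 with benzenesulfinic acid (CaCl2, CH2Cl2) should give the 2-(phenylsulfonyl)oxolane F6. Reaction of F6 in THF with bis(3,4-dimethoxyphenyl)zinc F7, prepared from commercial 3,4-dimethoxyphenylmagnesium bromide and ZnBr2, should give 13 with the same anti approach to the methyl groups and a regiochemistry fixed by the carbon–metal bond.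

## Further compounds

F1 | step 3 | (2R,3S)-4-methoxy-2,3-dimethyl-4-oxobutanoic acid | OC(=O)[C@H](C)[C@H](C)C(=O)OC
F2 | step 3 | methyl (2S,3R)-4-(ethylsulfanyl)-2,3-dimethyl-4-oxobutanoate | CCSC(=O)[C@H](C)[C@H](C)C(=O)OC
F3 | step 3 | methyl (2S,3R)-4-[4-(benzyloxy)-3,5-dimethoxyphenyl]-2,3-dimethyl-4-oxobutanoate | O=C(c1cc(OC)c(OCc2ccccc2)c(OC)c1)[C@H](C)[C@H](C)C(=O)OC
F4 | step 4 | (3S,4R,5S)-5-[4-(benzyloxy)-3,5-dimethoxyphenyl]-3,4-dimethyloxolan-2-one | O=C1O[C@H](c2cc(OC)c(OCc3ccccc3)c(OC)c2)[C@H](C)[C@@H]1C
F5 | step 4 | (2S,3R,4S)-4-[4-(benzyloxy)-3,5-dimethoxyphenyl]-4-hydroxy-2,3-dimethylbutanoic acid | O[C@H](c1cc(OC)c(OCc2ccccc2)c(OC)c1)[C@H](C)[C@H](C)C(O)=O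
F6 | step 6 | (3S,4R,5R)-5-[4-(benzyloxy)-3,5-dimethoxyphenyl]-3,4-dimethyl-2-(phenylsulfonyl)oxolane, anomer mixture | O=S(=O)(c1ccccc1)C1O[C@@H](c2cc(OC)c(OCc3ccccc3)c(OC)c2)[C@H](C)[C@@H]1C
F7 | step 6 | bis(3,4-dimethoxyphenyl)zinc | COc1ccc([Zn]c2ccc(OC)c(OC)c2)cc1OC
A1 | alternative 1 | methyl (2S,3R)-3-[4-(benzyloxy)-3,5-dimethoxyphenyl]-3-hydroxy-2-methylpropanoate | O[C@@H](c1cc(OC)c(OCc2ccccc2)c(OC)c1)[C@H](C)C(=O)OC
A2 | alternative 1 | (4R,5R)-5-[4-(benzyloxy)-3,5-dimethoxyphenyl]-4-methyloxolan-2-one | O=C1O[C@@H](c2cc(OC)c(OCc3ccccc3)c(OC)c2)[C@H](C)C1
A3 | alternative 1 | (3R,4R,5R)-5-[4-(benzyloxy)-3,5-dimethoxyphenyl]-3,4-dimethyloxolan-2-one | O=C1O[C@@H](c2cc(OC)c(OCc3ccccc3)c(OC)c2)[C@H](C)[C@H]1C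
A4 | alternative 2 | (2S,3R)-4-[4-(benzyloxy)-3,5-dimethoxyphenyl]-1-(3,4-dimethoxyphenyl)-2,3-dimethylbutane-1,4-dione | O=C(c1cc(OC)c(OCc2ccccc2)c(OC)c1)[C@H](C)[C@H](C)C(=O)c1ccc(OC)c(OC)c1
A5 | alternative 3 | dimethyl (2S,3S)-2-[4-(benzyloxy)-3,5-dimethoxyphenyl]-3-methylcyclopropane-1,1-dicarboxylate (aryl and methyl cis) | COc1cc([C@@H]2[C@H](C)C2(C(=O)OC)C(=O)OC)cc(OC)c1OCc1ccccc1
A6 | alternative 3 | dimethyl (2R,4R,5R)-5-[4-(benzyloxy)-3,5-dimethoxyphenyl]-2-(3,4-dimethoxyphenyl)-4-methyloxolane-3,3-dicarboxylate (2,5-cis, 4,5-trans) | COc1ccc([C@H]2O[C@@H](c3cc(OC)c(OCc4ccccc4)c(OC)c3)[C@H](C)C2(C(=O)OC)C(=O)OC)cc1OC
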